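All runs were generated by integration on assumed constants; noise was put on by code.

the same everywhere: left-handed substrate 0.050 M; right-handed substrate 0.050 M; gas 5.8 mM (held)

| flask | catalyst | added ligand | remark | time |
|---|---|---|---|---|
| grey | 5 mM | 7.7 mM | run made earlier |  |
| violet | 20 mM | 7.7 mM | run made earlier |  |
| amber | 10 mM | 15 mM | run made earlier |  |
| flask | 10 mM | 7.7 mM |  | 6.0 min |

- grey (time / min: right-handed substrate / %, left-handed substrate / %): 2.00: 48.2, 1.2; 4.00: 46.1, 0; 5.00: 46.0, 0; 8.00: 43.2, 0.1
- violet (time / min: right-handed substrate / %, left-handed substrate / %): 2.00: 42.2, 0; 4.00: 37.0, 0.3; 5.00: 32.7, 0.2; 8.00: 25.2, 0.5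
- amber (time / min: right-handed substrate / %, left-handed substrate / %): 0.833: 48.6, 5.2; 2.50: 46.3, 0.4; 5.00: 43.2, 0.2; 8.00: 38.4, 0.6

(readings scatter by 0.5 percentage points)

* whether the excess of right-handed substrate over left-handed substrate among what is left of the two reaches 98% by 6.0 min (no / yes)
* the highest excess of right-handed substrate over left-handed substrate among what is left of the two up to 6.0 min

- catalyst is single-handed; left-handed substrate and right-handed substrate are mirror images of each other, charged as a racemate, each of them at the stated concentration
- what was read earlier has a scatter of 0.5 percentage points, one standard deviation
- at the start none of the gas is in solution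

The right-handed substrate is the slow one, and its slowness is the thing to freeze. If the held gas and the catalyst keep acting on it at a steady level, its fall is pseudo-first-order. Between first and last readings, the grey run then loses 0.0183 min⁻¹ and the violet run 0.0859 min⁻¹. The flask's catalyst stands one doubling above grey and one below violet, so I take the geometric mean of the two, 0.0396 min⁻¹. This is the slow constant, the share of the right-handed substrate lost per minute in the flask. It leaves 39.4% at 6.0 min.

Two people then differ over the left-handed substrate, of which the wanted excess allows 0.0101 of the right-handed amount. The first reads 5.2% at 0.833 min in the amber run as a fast constant of 2.72 min⁻¹, so that ratio comes after about 1.69 min, which is shorter than 6.0 min. The second takes the amber run's last reading, 0.6%, as a floor. Against 39.4% that floor gives an excess of 97.0%, which is less than 98%. The first answers that this reading carries a scatter of 0.5 percentage points, and I side with the first.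

The forecast takes the first side, answering yes with a top of 99.9%, since the late left-handed readings “look like noise clipped at zero”.

The simulation answers yes, with a top of 100%.

    partner + catalyst + left-handed substrate → catalyst + left-handed product (k = 1900 M⁻² s⁻¹)
    partner + catalyst + right-handed substrate → catalyst + right-handed product (k = 16.0 M⁻² s⁻¹)
    gas ⇌ partner, rate k3*(csat - [partner]) (kL = 0.730 s⁻¹)
    partner → decomposed reagent (k = 0.0120 s⁻¹)
    catalyst + added ligand ⇌ idle complex, settled at all times (K = 69.0 M⁻¹)

The flask passes 98% at 1.19 min with 48.1% of right-handed substrate standing. The left-handed rest is then about 0.486%, beside a scatter of 0.5 points, so a single reading there does not tell that rest from zero. The second view's floor does not stand in this flask, which holds 0% of left-handed substrate at 3.00 min. For 60.0 min the slow constant gives 4.65% of right-handed substrate, and the flask holds 4.47%.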